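**Retrosynthetic overview**
1. The chain-bearing oxolane (ring O, the CH carrying the hexyl chain, two CH2, spiro C) is disconnected last. Cutting its O–C(spiro) bond and its CH2–CH2 bond gives the phthalide-bearing (S)-terminal epoxide and methyl (6S)-6-hydroxy-3-oxoheptanoate, whose ester carbon is an activating group that leaves as CO2.
2. Enabling feature: the spiro carbon is a masked ketone lying γ to both ring oxygens. In the chain-bearing oxolane the atoms O–CH(R)–CH2 are therefore an epoxide, and the CH2 next to the spiro carbon is the α-carbon of a β-keto ester. These four atoms are first parked in a temporary γ-butyrolactone, whose C=O is then exchanged for the neighbouring ketone carbon with extrusion of CO2.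
3. The β-keto ester comes from the dianion of methyl acetoacetate and (S)-propylene oxide, so the methyl-bearing carbinol centre comes from the chiral pool.
4. The epoxide comes from the 3-(oct-7-enyl)phthalide by epoxidation and hydrolytic kinetic resolution. That phthalide is made from 3,5-dimethoxybenzoyl chloride and 8-bromooct-1-ene by acylation, asymmetric transfer hydrogenation (sets C3), bromination and carbonylative lactonisation.
5. Ring order: phthalide lactone (step 4); then in step 8 the temporary γ-lactone, the methyl-bearing oxolane and, last of all, the chain-bearing oxolane.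

Key step: step 8

Remark: the SMILES is read as (3R) at the phthalide carbon and (2S,5R,7S) in the 1,6-dioxaspiro[4.4]nonane. This is the E,E isomer, with each alkyl group trans to the oxygen of the other ring. The spiro centre is acid-labile, so the final product is handled on base-washed silica.

**Step 1**
Reactants: 1 3,5-dimethoxybenzoyl chloride; 2 8-bromooct-1-ene
Product: 4 1-(3,5-dimethoxyphenyl)non-8-en-1-one, via oct-7-en-1-ylmagnesium bromide 3 (not isolated)
Conditions: Mg, THF, reflux; then 1, Fe(acac)3 (3 mol %), THF, −78 to 0 °C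
Reagents that add atoms: none
Why: Iron-catalysed acylation of a Grignard reagent with an acid chloride (Kochi/Fürstner-type cross-coupling) is much faster than addition to the ketone formed, so it should stop at 4 and leave the terminal alkene untouched; no stereocentre is formed.

**Step 2**
Reactants: 4 1-(3,5-dimethoxyphenyl)non-8-en-1-one
Product: 5 (1R)-1-(3,5-dimethoxyphenyl)non-8-en-1-ol
Conditions: RuCl[(R,R)-TsDPEN](p-cymene) (1 mol %), HCO2H–Et3N (5:2), 30 °C
Reagents that add atoms: none
Why: In the Noyori–Ikariya asymmetric transfer hydrogenation of an aryl alkyl ketone the (R,R)-catalyst should set the (R)-carbinol centre through its CH/π-organised six-membered transition state, and the outer-sphere mechanism leaves the isolated alkene alone.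

**Step 3**
Reactants: 5 (1R)-1-(3,5-dimethoxyphenyl)non-8-en-1-ol
Product: 6 (1R)-1-(2-bromo-3,5-dimethoxyphenyl)non-8-en-1-ol
Conditions: NBS (1.0 equiv), MeCN, −10 to 0 °C, dark
Reagents that add atoms: N-bromosuccinimide, O=C1CCC(=O)N1Br
Why: Electrophilic aromatic bromination should go to the position para to one methoxy group and ortho to the other, next to the side chain (the site between the two methoxy groups is more hindered), and the doubly activated ring outruns the terminal alkene; the stereocentre is not involved.

**Step 4**
Reactants: 6 (1R)-1-(2-bromo-3,5-dimethoxyphenyl)non-8-en-1-ol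
Product: 7 (3R)-5,7-dimethoxy-3-(oct-7-en-1-yl)-2-benzofuran-1(3H)-one
Conditions: CO (1 atm), Pd(OAc)2 (5 mol %), Xantphos (6 mol %), Et3N, toluene, 100 °C
Reagents that add atoms: carbon monoxide, [C-]#[O+]
Why: Palladium-catalysed carbonylative lactonisation (oxidative addition, CO insertion, 5-exo-trig capture of the acyl-palladium by the benzylic hydroxyl) closes the phthalide without breaking the carbinol C–O bond, so (R) is retained, and the weak amine base should not epimerise C3.

**Step 5**
Reactants: 7 (3R)-5,7-dimethoxy-3-(oct-7-en-1-yl)-2-benzofuran-1(3H)-one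
Product: 8 (3R)-5,7-dimethoxy-3-[6-(oxiran-2-yl)hexyl]-2-benzofuran-1(3H)-one (both epimers at the oxirane carbon)
Conditions: mCPBA, CH2Cl2, 0 °C to rt
Reagents that add atoms: 3-chloroperoxybenzoic acid, OOC(=O)c1cccc(Cl)c1
Why: Prilezhaev epoxidation of the only alkene; the remote C3 centre exerts no control, so both oxirane epimers are expected and the new centre is corrected in step 6.

**Step 6**
Reactants: 8 (3R)-5,7-dimethoxy-3-[6-(oxiran-2-yl)hexyl]-2-benzofuran-1(3H)-one
Product: 9 (3R)-5,7-dimethoxy-3-{6-[(2S)-oxiran-2-yl]hexyl}-2-benzofuran-1(3H)-one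
Conditions: (S,S)-(salen)Co(III)OAc (1 mol %), H2O (0.55 equiv), THF, 0 °C to rt
Reagents that add atoms: none
Why: In the Jacobsen hydrolytic kinetic resolution the (S,S)-catalyst hydrolyses the (R)-oxirane epimer much faster, so catalyst control should leave the (S)-oxirane 9, which is easily separated from the polar diol and carries the future carbinol centre of the chain-bearing oxolane.

**Step 7**
Reactants: 10 methyl acetoacetate; 11 (S)-propylene oxide
Product: 13 methyl (6S)-6-hydroxy-3-oxoheptanoate, via sodium lithium dianion of methyl acetoacetate 12 (not isolated)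
Conditions: NaH, THF, 0 °C; n-BuLi, 0 °C; 11, 0 °C to rt; AcOH (2 equiv), −20 °C
Reagents that add atoms: none
Why: In the Weiler dianion alkylation the more reactive γ-carbon attacks the CH2 terminus of the epoxide (SN2), so the (S)-centre of 11 is carried over unchanged, and the buffered quench avoids cyclodehydration.

**Step 8**
Reactants: 9 (3R)-5,7-dimethoxy-3-{6-[(2S)-oxiran-2-yl]hexyl}-2-benzofuran-1(3H)-one; 13 methyl (6S)-6-hydroxy-3-oxoheptanoate
Product: 18 (3R)-5,7-dimethoxy-3-{6-[(2S,5R,7S)-7-methyl-1,6-dioxaspiro[4.4]nonan-2-yl]hexyl}-2-benzofuran-1(3H)-one, via sodium enolate of the β-keto ester 14 (not isolated), via α-acyl-γ-butyrolactone 15 (not isolated), via hemiketal lactone 16 (not isolated), via lactol alcohol 17 (not isolated)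
Conditions: 13 (1.2 equiv), NaOMe (1.2 equiv), MeOH, 55 °C; evaporate; 1 M aq H2SO4–1,4-dioxane (1:1), 85 °C, same flask; NaHCO3 work-up
Reagents that add atoms: none
Why: NaOMe turns 13 into its soft enolate 14 (conjugate acid pKa about 11, too weak a base to deprotonate the phthalide C3–H and too soft to attack its hindered carbonyl), whose α-carbon opens the oxirane of 9 by SN2 attack at the unhindered CH2 terminus, so the C–O bond of the (S)-carbinol carbon is never touched, and the alkoxide set free lactonises on the ester (5-exo-trig) to 15, the classical acetoacetate–epoxide route to α-acyl-γ-butyrolactones. In hot dilute acid the free (S)-hydroxyl adds to the ketone (5-exo-trig) and closes the methyl-bearing oxolane first as hemiketal 16, while the second oxygen is still locked in the lactone. Hydrolysis of this β-keto-activated lactone is made irreversible by loss of CO2 from the β-keto acid (the stereorandom α-carbon becomes the ring CH2), whereas the phthalide has no such exit and merely re-closes if it opens, which secures the chemoselectivity between the two lactones. Lactol 17 ionises to the oxolanyl oxocarbenium ion and the liberated (S)-alcohol attacks it (5-exo-trig), closing the chain-bearing oxolane as the last ring; the water used in the hydrolysis is returned here, so the net change from 15 is loss of CO2 only. The closest known reactions are the acid hydrolysis–decarboxylation of α-acyl-γ-butyrolactones to γ-hydroxy ketones and the conversion of α-(4-hydroxybutanoyl)-γ-butyrolactone into 1,6-dioxaspiro[4.4]nonane. The spiro carbon is the only new stereocentre and is set under thermodynamic control by the two (S)-carbinol centres, the (5R) E,E isomer having each alkyl group trans to the oxygen of the other ring (both C–O bonds pseudoaxial, both alkyl groups pseudoequatorial); this bias is expected to be modest, so the (5S) epimer is separated on base-washed silica and returned to the same acid.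

**Compound list**
1 | 3,5-dimethoxybenzoyl chloride | COc1cc(OC)cc(c1)C(=O)Cl | starting material
2 | 8-bromooct-1-ene | C=CCCCCCCBr | starting material
3 | oct-7-en-1-ylmagnesium bromide | C=CCCCCCC[Mg]Br | intermediate
4 | 1-(3,5-dimethoxyphenyl)non-8-en-1-one | COc1cc(OC)cc(c1)C(=O)CCCCCCC=C | intermediate
5 | (1R)-1-(3,5-dimethoxyphenyl)non-8-en-1-ol | COc1cc(OC)cc(c1)[C@H](O)CCCCCCC=C | intermediate
6 | (1R)-1-(2-bromo-3,5-dimethoxyphenyl)non-8-en-1-ol | COc1cc(OC)c(Br)c(c1)[C@H](O)CCCCCCC=C | intermediate
7 | (3R)-5,7-dimethoxy-3-(oct-7-en-1-yl)-2-benzofuran-1(3H)-one | COc1cc(OC)c2c(c1)[C@@H](CCCCCCC=C)OC2=O | intermediate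
8 | (3R)-5,7-dimethoxy-3-[6-(oxiran-2-yl)hexyl]-2-benzofuran-1(3H)-one, both oxirane epimers | COc1cc(OC)c2c(c1)[C@@H](CCCCCCC1CO1)OC2=O | intermediate
9 | (3R)-5,7-dimethoxy-3-{6-[(2S)-oxiran-2-yl]hexyl}-2-benzofuran-1(3H)-one | COc1cc(OC)c2c(c1)[C@@H](CCCCCC[C@H]1CO1)OC2=O | intermediate
10 | methyl acetoacetate | CC(=O)CC(=O)OC | starting material
11 | (S)-propylene oxide | C[C@H]1CO1 | starting material
12 | sodium lithium dianion of methyl acetoacetate | [Na+].[Li+].C=C([O-])C=C([O-])OC | intermediate
13 | methyl (6S)-6-hydroxy-3-oxoheptanoate | C[C@H](O)CCC(=O)CC(=O)OC | intermediate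
14 | sodium enolate of methyl (6S)-6-hydroxy-3-oxoheptanoate | [Na+].C[C@H](O)CCC([O-])=CC(=O)OC | intermediate
15 | (3R)-3-{6-[(2S)-4-[(4S)-4-hydroxypentanoyl]-5-oxooxolan-2-yl]hexyl}-5,7-dimethoxy-2-benzofuran-1(3H)-one, both epimers at the acyl-bearing carbon | COc1cc(OC)c2c(c1)[C@@H](CCCCCC[C@H]1CC(C(=O)CC[C@H](C)O)C(=O)O1)OC2=O | intermediate
16 | (3R)-3-{6-[(2S)-4-[(5S)-2-hydroxy-5-methyloxolan-2-yl]-5-oxooxolan-2-yl]hexyl}-5,7-dimethoxy-2-benzofuran-1(3H)-one (hemiketal form of 15) | COc1cc(OC)c2c(c1)[C@@H](CCCCCC[C@H]1CC(C3(O)CC[C@H](C)O3)C(=O)O1)OC2=O | intermediate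
17 | (3R)-3-{(7S)-7-hydroxy-9-[(5S)-2-hydroxy-5-methyloxolan-2-yl]nonyl}-5,7-dimethoxy-2-benzofuran-1(3H)-one | COc1cc(OC)c2c(c1)[C@@H](CCCCCC[C@H](O)CCC1(O)CC[C@H](C)O1)OC2=O | intermediate
18 | (3R)-5,7-dimethoxy-3-{6-[(2S,5R,7S)-7-methyl-1,6-dioxaspiro[4.4]nonan-2-yl]hexyl}-2-benzofuran-1(3H)-one | COc1cc(OC)c2c(c1)[C@@H](CCCCCC[C@H]1CC[C@@]3(CC[C@H](C)O3)O1)OC2=O | target

Total step count: 8. Longest linear sequence: 7 steps (steps 1–6 and 8).

**Steps most likely to fail**

**Step 8.**
- **What may go wrong:**
  - C-alkylation of the soft enolate by the unactivated oxirane may be slower than opening of the oxirane by methoxide.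
  - It may also be slower than retro-Claisen deacylation of the acyl lactone.
  - The thermodynamic bias at the spiro carbon may be too small.
- **Fallback:** an alkyne serves as the masked ketone. The fallback sets out from 9 and 11 and returns at 18.
- 11 is opened by lithiated 1-(trimethylsilyl)propyne to (2S)-6-(trimethylsilyl)hex-5-yn-2-ol F1.
- F1 is O-silylated (TBSCl, imidazole) to the bis-silyl compound F2, and this is C-desilylated (K2CO3, MeOH) to the terminal alkyne silyl ether F3.
- Deprotonation of F3 (n-BuLi) and BF3·OEt2 at −78 °C (Yamaguchi–Hirao alkynylation) opens 9 at its CH2 terminus to the homopropargylic alcohol F4.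
- HF·pyridine then frees the alkynediol F5.
- (Ph3P)AuCl/AgOTf (or PdCl2(MeCN)2) in THF effects the known double hydroalkoxylation of an alkynediol: 5-exo-dig attack of the methyl carbinol, followed by addition of the second hydroxyl to the enol ether. This gives 18.

**Step 4.**
- **What may go wrong:**
  - Oxidative addition into the di-ortho-substituted, electron-rich C–Br bond may be sluggish.
  - Heck-type consumption or isomerisation of the terminal alkene, and protodebromination, could then compete.
- **Fallback:** polar carboxylation replaces palladium catalysis. The fallback sets out from 6 and returns at 7.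
- 6 is treated with n-BuLi (2.2 equiv, THF, −78 °C; deprotonation and bromine–lithium exchange) and then with CO2, giving the hydroxy acid F6.
- F6 lactonises to 7 on acidification (cat. TsOH, toluene) without touching the carbinol C–O bond.

**Step 7.**
- **What may go wrong:**
  - γ-Alkylation of the dianion by the epoxide may be incomplete.
  - The hydroxy keto ester may cyclodehydrate to the oxolanylidene acetate during work-up or chromatography.
- **Fallback:** the acyl side is built first. The fallback sets out from 11 and returns at 13.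
- 11 is opened with dimethyl malonate (NaOMe, MeOH) to the lactone ester F7.
- Krapcho demethoxycarbonylation (LiCl, wet DMSO, 140 °C) gives (S)-γ-valerolactone F8.
- Crossed Claisen acylation of the lithium enolate of methyl acetate (LDA, MeOAc, THF, −78 °C, excess enolate) with F8 opens the lactone to 13.

**Further compounds**
F1 | step 8 | (2S)-6-(trimethylsilyl)hex-5-yn-2-ol | C[C@H](O)CCC#C[Si](C)(C)C
F2 | step 8 | tert-butyl(dimethyl){[(2S)-6-(trimethylsilyl)hex-5-yn-2-yl]oxy}silane | C[C@H](O[Si](C)(C)C(C)(C)C)CCC#C[Si](C)(C)C
F3 | step 8 | tert-butyl[(2S)-hex-5-yn-2-yloxy]dimethylsilane | C[C@H](O[Si](C)(C)C(C)(C)C)CCC#C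
F4 | step 8 | (3R)-3-[(7S,13S)-13-{[tert-butyl(dimethyl)silyl]oxy}-7-hydroxytetradec-9-yn-1-yl]-5,7-dimethoxy-2-benzofuran-1(3H)-one | COc1cc(OC)c2c(c1)[C@@H](CCCCCC[C@H](O)CC#CCC[C@H](C)O[Si](C)(C)C(C)(C)C)OC2=O
F5 | step 8 | (3R)-3-[(7S,13S)-7,13-dihydroxytetradec-9-yn-1-yl]-5,7-dimethoxy-2-benzofuran-1(3H)-one | COc1cc(OC)c2c(c1)[C@@H](CCCCCC[C@H](O)CC#CCC[C@H](C)O)OC2=O
F6 | step 4 | 2-[(1R)-1-hydroxynon-8-en-1-yl]-4,6-dimethoxybenzoic acid | COc1cc(OC)c(C(=O)O)c(c1)[C@H](O)CCCCCCC=C
F7 | step 7 | methyl (5S)-5-methyl-2-oxooxolane-3-carboxylate | COC(=O)C1C[C@H](C)OC1=O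
F8 | step 7 | (5S)-5-methyloxolan-2-one | C[C@H]1CCC(=O)O1
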